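**Remark on labels.** The atom labels C2, C3, C4, C4a (half A) and C2′, C3′, C4′ (half B) are those of the two chroman-2-one rings of the target and are kept for the corresponding atoms in every intermediate. In the cyclopropanes 18 and 19 the spiro carbon is C3′, the ester-bearing carbon is C3 and the anisyl-bearing carbon is C4. Compound numbers are those of the steps and the compound list.

## Analysis of the target

The target is a 3,3′-linked pair of 4-aryl-chroman-2-ones (3,4-dihydrocoumarins). Half A (unprimed) has a phloroglucinol-type benzo ring (5,7-dihydroxy), half B (primed) a fully oxygenated one (5′,6′,7′,8′-tetrahydroxy), and C4 and C4′ each carry a 4-hydroxyphenyl group. The four stereocentres C4, C3, C3′, C4′ are contiguous and have the configuration R, S, S, R. In each δ-lactone the C3 substituent and the C4 aryl group are cis, so the core looks C2-symmetric although the two halves differ in constitution. C3 and C3′ are α to aryl-ester carbonyls and enolise easily, and the cis arrangement is unlikely to be the thermodynamic one, so these centres must be set late and kept away from base. The lactones are acylating aryl esters, and the eight phenols, above all the tetrahydroxybenzene ring of half B, are oxidised readily by air. The difficulty lies in the congested C3–C3′ bond between two diarylmethine carbons, in telling two nearly identical halves apart, and in relating four stereocentres across that bond. The strategy rests on one feature of half A: C4 carries an oxygenated aryl donor and stands 1,3 (through C3) to C3′, the α-carbon of the lactone B carbonyl C2′. A bond between C4 and C3′ therefore defines a donor–acceptor cyclopropane (C3′, C3, C4) spiro-fused to lactone B, from which the C4–C4a bond to the symmetrical phloroglucinol ring can be made with transfer of configuration.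

## Retrosynthetic reasoning

**24 to 22.** The lactone A bond C2–O1 and the eight phenolic O–H bonds are cut first. This leads back to the nonamethyl ether methyl ester 22, in which lactone B is intact and all four stereocentres are present. Methyl ethers survive every earlier step, and the phloroglucinol ring is symmetrical, so either ortho-hydroxyl closes the same lactone. The forward step needs only a Lewis acid and aqueous acid (through seco acid 23), which keeps the base-labile cis centres C3 and C3′ untouched.

**22 to 19 and 20.** The bond C4–C4a is cut and C4 is reconnected to C3′, giving spirocyclopropane 19 and 1,3,5-trimethoxybenzene 20.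
- Why here: C4–C4a is the most hindered bond of half A, and the only one that joins a symmetrical nucleophile (no regiochemistry in the arene) to a carbon that can be made electrophilic by the donor aryl group and the lactone acceptor.
- C4: rear-side attack of the arene turns the cis ester/aryl geometry of 19 into the C3/C4 relation of the target.
- C3′: the carbon leaves as the lactone B enolate (enol 21) and is protonated anti to the C4′ aryl group, which gives the cis lactone B.
- Spiro carbon: its configuration in 19 is erased, so 19 is written with the spiro configuration that its synthesis delivers (ester and anisyl on the face of C4′).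

**19 to 18.** The C3–H bond is traced to a C3–Br bond. Cis ester and aryl on a cyclopropane is the crowded arrangement, and ring closures of sulfur ylides or α-halo enolates put these groups trans. The hydrogen is therefore delivered last, by a bulky silane to the C3 radical on the face away from the aryl group. Both bromo epimers of 18 give the same radical, so the step is stereoconvergent.

**18 to 14 and 15.** Both bonds to the ester carbon (C3–C4 and C3–C3′) are cut, which gives the E-benzylidene lactone 14 and methyl dibromoacetate 15 (Michael-initiated ring closure). Attack on the benzylidene carbon anti to the pseudoaxial C4′ aryl group fixes C4 relative to C4′. The other cyclopropane disconnection, at the anisyl-bearing carbon, was set aside for three reasons: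
- It needs an ester-bearing alkylidene lactone whose stable geometry (ester anti to the lactone carbonyl) gives C3 the wrong sense on anti attack.
- The C4′–H of that alkene is vinylogously acidic, and its loss would lead to an achiral coumarin.
- A benzylic ylide would again place aryl and ester trans.

**14 to 9 and 10.** The C3′=C4 double bond is cut by an aldol condensation (through aldol 12) between lactone B 9 and 4-methoxybenzaldehyde 10. The E geometry is the stable one and is the one that the anti attack in the next step requires.

**9 to 7 and 8.** The C4′–aryl bond is cut: rhodium-catalysed asymmetric 1,4-addition of boronic acid 8 to coumarin 7. This is the only catalyst-controlled stereocentre; C4, C3 and C3′ are all derived from it.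

**7 to 4 and 5, and 4 to 1.** The coumarin is opened at C4a′–C4′ and at the lactone C–O bond, giving phenol 4 and ethyl propiolate 5 (hydroarylation and lactonisation at the one free ring position). The phenol oxygen of 4 is placed on 1,2,3,4-tetramethoxybenzene 1 by ortho-lithiation, borylation and oxidation.

## Alternatives that were turned down

**Alternative 1: twofold directed C–H arylation of a dibenzylsuccinamide.**
- Disconnection: both C4–aryl and C4′–aryl bonds to the 4-methoxyphenyl groups are cut. This leaves the (2S,3S)-succinic bis(quinolin-8-yl)amide A1, which carries a 2,4,6-trimethoxybenzyl and a pentamethoxybenzyl arm.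
- Forward key step: palladium-catalysed, amide-directed arylation of both benzylic methylene groups with 4-iodoanisole A2 and a silver carboxylate, to give the bis(diarylmethyl)succinamide A3.
- For it: both diarylmethines are made in one operation with the same aryl group, the C3/C3′ pair comes from a lignan-type succinate, and no strained intermediate is needed. It is more convergent than the chosen route and uses the near-symmetry of the target better.
- Against it:
  - Each methylene is flanked by a 2,6-dimethoxylated ring, which hinders palladacycle formation.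
  - Two directing groups on adjacent carbons compete for the metal.
  - The facial sense of the C–H cleavage must be the same at two centres, the second on a bulkier substrate.
  - Two hindered quinolinyl amides must then be turned into aryl lactones under conditions that endanger C3 and C3′.
  - The unsymmetrical A1 itself needs two stereoselective alkylations.
- In its place the chosen strategy offers an acid-only endgame with no auxiliary removal, and one separate control element for each centre.

**Alternative 2: biomimetic double hydroarylation of a bis(4-hydroxybenzylidene)succinate.**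
- Disconnection: C4–C4a and C4′–C4a′ are cut, leading to the mixed diaryl (E,E)-succinate A4.
- Forward key step: under a chiral Brønsted acid each ester arene attacks its own benzylidene carbon, both lactone rings close, and two enols are protonated, to give the hexamethyl ether A5.
- For it: it is by far the shortest plan. Two rings and four stereocentres come from an achiral diene diester of Stobbe type, and the 4-hydroxyphenyl groups need no protection. On step economy it is stronger than the chosen route.
- Against it:
  - One catalyst has to govern two separate Friedel–Crafts closures and two protonations.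
  - The second closure is ruled by the first stereocentre (match or mismatch), not by the catalyst.
  - Both protonations must give the cis lactone.
  - The tetramethoxyphenyl ester can react only through its single, hindered free position.
  - Bis(benzylidene)succinates have a competing electrocyclisation path to aryl-dihydronaphthalenes.
- The chosen strategy gives up brevity for stepwise, assignable control of each centre.

**Alternative 3: twofold asymmetric hydrogenation of a flat 3,3′-bicoumarin.**
- Disconnection: the four C–H bonds at C3, C4, C3′ and C4′ are cut, leading to the 4,4′-diaryl-3,3′-bicoumarin A6.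
- Forward key step: twofold syn hydrogenation on an iridium catalyst with a chiral N,P ligand, to give the octamethyl ether A7.
- For it: syn addition guarantees the cis relation inside each ring. On this point it is stronger than the chosen route, which relies on a kinetic protonation at C3′ and a radical hydrogen transfer at C3. The precursor is also flat and robust.
- Against it:
  - Two tetrasubstituted, conjugated, electron-rich and doubly flanked coumarin double bonds are among the least reactive hydrogenation substrates.
  - A6 is a twisted, biaryl-like diene, so the catalyst must select one face of each alkene.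
  - The second reduction, and with it the relation between the halves (C3 to C3′), falls under substrate control.
  - The unsymmetrical A6 needs a cross-coupling of two hindered coumarins.
- The chosen strategy fixes the C3/C3′ relation by a substitution and a protonation on an sp3 framework and avoids the hindered hydrogenations.

Key step: step 8

Remark: the sense of induction in step 3 is assigned by analogy with the unsubstituted coumarin (same CIP priorities at C4); if it were opposite on 7, (S)-SEGPHOS would be used.

## Route

Step 1
Reactants: 1 1,2,3,4-tetramethoxybenzene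
Product: 4 2,3,4,5-tetramethoxyphenol, via aryllithium 2 (not isolated), via arylboronate 3 (not isolated)
Conditions: n-BuLi, TMEDA, THF, 0 °C; B(OMe)3, −78 °C to rt; then H2O2, AcOH, 0 °C to rt
Reagents that add atoms: hydrogen peroxide, OO
Why: Directed ortho-metalation (the only ring C–H type, ortho to a methoxy group), borylation and peroxide oxidation of the aryl–boron bond (1,2-aryl shift to oxygen) should give the phenol in one pot.

Step 2
Reactants: 4 2,3,4,5-tetramethoxyphenol; 5 ethyl propiolate
Product: 7 5,6,7,8-tetramethoxy-2H-chromen-2-one, via Z-hydroxycinnamate 6 (not isolated)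
Conditions: Pd(OAc)2 (5 mol %), CF3CO2H/CH2Cl2, rt
Reagents that add atoms: none
Why: Pd(OAc)2-catalysed hydroarylation of the propiolate (Fujiwara-type coumarin synthesis) at the single free position ortho to the hydroxyl gives the Z-cinnamate 6, which lactonises in the acidic medium.

Step 3
Reactants: 7 5,6,7,8-tetramethoxy-2H-chromen-2-one; 8 4-methoxyphenylboronic acid (excess)
Product: 9 (4R)-5,6,7,8-tetramethoxy-4-(4-methoxyphenyl)chroman-2-one (lactone B)
Conditions: Rh(acac)(C2H4)2 (3 mol %), (R)-SEGPHOS, dioxane/H2O 10:1, 60 °C
Reagents that add atoms: none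
Why: Hayashi–Miyaura asymmetric 1,4-addition: the aryl–rhodium species adds to C4 on the face chosen by the bisphosphine and the oxa-π-allyl rhodium intermediate is protonated by water; an ethylene complex is the rhodium source so that no achiral diene competes with the ligand, and (R)-SEGPHOS is expected to set the (4R) centre (C4′ of the target).

Step 4
Reactants: 9 lactone B; 10 4-methoxybenzaldehyde
Product: 12 (3R,4R)-3-[hydroxy(4-methoxyphenyl)methyl]-5,6,7,8-tetramethoxy-4-(4-methoxyphenyl)chroman-2-one (both carbinol epimers), via lithium enolate 11 (not isolated)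
Conditions: LiN(SiMe3)2, THF, −78 °C; 10, −78 °C; AcOH quench at −78 °C
Reagents that add atoms: none
Why: Lithium enolate aldol addition at low temperature (where the aryl-ester enolate does not fragment); the aldehyde should add trans to the pseudoaxial C4 aryl group, and the C3 and carbinol configurations do not matter because both are removed in step 5.

Step 5
Reactants: 12 aldol adduct
Product: 14 (4R,E)-5,6,7,8-tetramethoxy-3-(4-methoxybenzylidene)-4-(4-methoxyphenyl)chroman-2-one, via mesylate 13 (not isolated)
Conditions: MsCl, Et3N, CH2Cl2, 0 °C to rt
Reagents that add atoms: none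
Why: Mesylation of the 4-methoxybenzylic alcohol and elimination (E1cB or E1) give the conjugated exocyclic alkene as the more stable E isomer (aryl anti to the lactone carbonyl); the amine is too weak a base to move the double bond into the ring, so C4 is kept.

Step 6
Reactants: 14 E-benzylidene lactone; 15 methyl dibromoacetate
Product: 18 methyl (1R,3S,4′R)-2-bromo-5′,6′,7′,8′-tetramethoxy-3,4′-bis(4-methoxyphenyl)-2′-oxospiro[cyclopropane-1,3′-chromane]-2-carboxylate (both C2 epimers), via lithium dibromoenolate 16 (not isolated), via Michael adduct enolate 17 (not isolated)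
Conditions: LiN(SiMe3)2 added to 14 and 15, THF, −78 to −30 °C
Reagents that add atoms: none
Why: Michael-initiated ring closure: enolate 16 adds to the benzylidene carbon on the face opposite the pseudoaxial C4′ aryl group, which sets C4, and the lactone enolate 17 displaces bromide (3-exo-tet) with the alkene geometry kept; the bromo centre and the spiro centre are stereochemically irrelevant because they are replaced in steps 7 and 8.

Step 7
Reactants: 18 bromocyclopropane
Product: 19 methyl (1R,2S,3S,4′R)-5′,6′,7′,8′-tetramethoxy-3,4′-bis(4-methoxyphenyl)-2′-oxospiro[cyclopropane-1,3′-chromane]-2-carboxylate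
Conditions: (Me3Si)3SiH, Et3B, air, toluene, 0 °C
Reagents that add atoms: none
Why: Radical-chain debromination: the α-ester cyclopropyl radical takes hydrogen from the bulky silane on the face opposite the vicinal 4-methoxyphenyl group and C4′, so both bromo epimers converge on the cyclopropane with ester and aryl cis; the low temperature and the fast hydrogen donor keep the cyclopropyl radical from ring opening.

Step 8
Reactants: 19 spirocyclopropane; 20 phloroglucinol trimethyl ether
Product: 22 methyl (2S,3R)-3-(4-methoxyphenyl)-2-[(3S,4R)-5,6,7,8-tetramethoxy-4-(4-methoxyphenyl)-2-oxochroman-3-yl]-3-(2,4,6-trimethoxyphenyl)propanoate, via lactone B enol 21 (not isolated)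
Conditions: Sc(OTf)3 (10 mol %), arene in threefold excess, CH2Cl2, 0 °C to rt
Reagents that add atoms: none
Why: Sc(OTf)3 binds the lactone carbonyl and polarises the C4–C3′ bond between the anisyl-bearing donor carbon and the spiro acceptor carbon; 20 attacks C4 from the side opposite C3′ in an SN2-like Friedel–Crafts alkylation, so C4–C4a forms as C4–C3′ breaks, and the arenium proton is passed to the scandium-bound enolate (21). The closest known reaction type is the Lewis-acid-catalysed, invertive ring opening of donor–acceptor cyclopropanes, spirocyclopropyl oxindoles included, by electron-rich arenes. No ring is closed. C4 is controlled by inversion, which turns the cis ester/aryl geometry of 19 into the target C3/C4 relation while C3 itself is untouched. C3′ is controlled by protonation of the planar enolate on the face anti to the pseudoaxial C4′ aryl group, which gives the cis lactone B whatever the spiro configuration of 19 was. Cleavage of C4–C3′ and not C4–C3 is needed and is secured by the quaternary C3′, which releases more strain and leaves as the better-stabilised aryl-ester enolate. Substitution must also outrun ionisation to the 4-methoxybenzyl cation, for which a low temperature, a non-ionising solvent and an excess of the strongly nucleophilic arene are used. The arene is symmetrical, so only one regioisomer can form.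

Step 9
Reactants: 22 nonamethyl ether methyl ester
Product: 24 (3S,3′S,4R,4′R)-5,5′,6′,7,7′,8′-hexahydroxy-4,4′-bis(4-hydroxyphenyl)-[3,3′-bichromane]-2,2′-dione, via seco acid 23 (not isolated)
Conditions: BBr3 (excess), CH2Cl2, −78 °C to rt; then degassed 1 M HCl, rt, under argon
Reagents that add atoms: none
Why: BBr3 cleaves all ten O–CH3 bonds (nine aryl ethers and the methyl ester) by bromide attack on the boron-activated methyl groups; on acidic work-up the borates hydrolyse and one of the two equivalent ortho-hydroxyls of the phloroglucinol ring closes lactone A on the carboxyl group (6-exo-trig acyl substitution); no base is used, so C3 and C3′ keep their configuration.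

## Compound list

1 | 1,2,3,4-tetramethoxybenzene | COc1ccc(OC)c(OC)c1OC | starting material
2 | (2,3,4,5-tetramethoxyphenyl)lithium | [Li]c1cc(OC)c(OC)c(OC)c1OC | intermediate
3 | dimethyl (2,3,4,5-tetramethoxyphenyl)boronate | COB(OC)c1cc(OC)c(OC)c(OC)c1OC | intermediate
4 | 2,3,4,5-tetramethoxyphenol | Oc1cc(OC)c(OC)c(OC)c1OC | intermediate
5 | ethyl propiolate | C#CC(=O)OCC | starting material
6 | ethyl (Z)-3-(2-hydroxy-3,4,5,6-tetramethoxyphenyl)acrylate | CCOC(=O)/C=C\c1c(O)c(OC)c(OC)c(OC)c1OC | intermediate
7 | 5,6,7,8-tetramethoxy-2H-chromen-2-one | O=C1C=Cc2c(OC)c(OC)c(OC)c(OC)c2O1 | intermediate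
8 | 4-methoxyphenylboronic acid | COc1ccc(cc1)B(O)O | starting material
9 | (4R)-5,6,7,8-tetramethoxy-4-(4-methoxyphenyl)chroman-2-one (lactone B) | O=C1Oc2c(OC)c(OC)c(OC)c(OC)c2[C@@H](c2ccc(OC)cc2)C1 | intermediate
10 | 4-methoxybenzaldehyde | COc1ccc(C=O)cc1 | starting material
11 | lithium enolate of 9 | [Li]OC1Oc2c(OC)c(OC)c(OC)c(OC)c2[C@@H](c2ccc(OC)cc2)C=1 | intermediate
12 | (3R,4R)-3-[hydroxy(4-methoxyphenyl)methyl]-5,6,7,8-tetramethoxy-4-(4-methoxyphenyl)chroman-2-one, both carbinol epimers | O=C1Oc2c(OC)c(OC)c(OC)c(OC)c2[C@@H](c2ccc(OC)cc2)[C@@H]1C(O)c1ccc(OC)cc1 | intermediate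
13 | methanesulfonate of 12 | O=C1Oc2c(OC)c(OC)c(OC)c(OC)c2[C@@H](c2ccc(OC)cc2)[C@@H]1C(OS(C)(=O)=O)c1ccc(OC)cc1 | intermediate
14 | (4R,E)-5,6,7,8-tetramethoxy-3-(4-methoxybenzylidene)-4-(4-methoxyphenyl)chroman-2-one | O=C1Oc2c(OC)c(OC)c(OC)c(OC)c2[C@@H](c2ccc(OC)cc2)/C1=C\c1ccc(OC)cc1 | intermediate
15 | methyl dibromoacetate | COC(=O)C(Br)Br | starting material
16 | lithium enolate of 15 | [Li]OC(OC)=C(Br)Br | intermediate
17 | lithium enolate of the Michael adduct of 16 to 14 (C4 set, chain CH(anisyl)–CBr2–CO2Me on C3′) | [Li]OC1Oc2c(OC)c(OC)c(OC)c(OC)c2[C@@H](c2ccc(OC)cc2)C=1[C@H](c1ccc(OC)cc1)C(Br)(Br)C(=O)OC | intermediate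
18 | methyl (1R,3S,4′R)-2-bromo-5′,6′,7′,8′-tetramethoxy-3,4′-bis(4-methoxyphenyl)-2′-oxospiro[cyclopropane-1,3′-chromane]-2-carboxylate, both C2 epimers (anisyl cis to C4′) | O=C1Oc2c(OC)c(OC)c(OC)c(OC)c2[C@@H](c2ccc(OC)cc2)[C@]13C(Br)(C(=O)OC)[C@H]3c1ccc(OC)cc1 | intermediate
19 | methyl (1R,2S,3S,4′R)-5′,6′,7′,8′-tetramethoxy-3,4′-bis(4-methoxyphenyl)-2′-oxospiro[cyclopropane-1,3′-chromane]-2-carboxylate (ester and anisyl cis to each other and to C4′) | O=C1Oc2c(OC)c(OC)c(OC)c(OC)c2[C@@H](c2ccc(OC)cc2)[C@]13[C@@H](C(=O)OC)[C@H]3c1ccc(OC)cc1 | intermediate
20 | 1,3,5-trimethoxybenzene (phloroglucinol trimethyl ether) | COc1cc(OC)cc(OC)c1 | starting material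
21 | lactone B enol of 22 (2-hydroxy-4H-chromene form, scandium-bound in the flask) | COC(=O)[C@@H]([C@H](c1ccc(OC)cc1)c1c(OC)cc(OC)cc1OC)C1=C(O)Oc2c(OC)c(OC)c(OC)c(OC)c2[C@H]1c1ccc(OC)cc1 | intermediate
22 | methyl (2S,3R)-3-(4-methoxyphenyl)-2-[(3S,4R)-5,6,7,8-tetramethoxy-4-(4-methoxyphenyl)-2-oxochroman-3-yl]-3-(2,4,6-trimethoxyphenyl)propanoate | COC(=O)[C@@H]([C@H](c1ccc(OC)cc1)c1c(OC)cc(OC)cc1OC)[C@H]1C(=O)Oc2c(OC)c(OC)c(OC)c(OC)c2[C@H]1c1ccc(OC)cc1 | intermediate
23 | (2S,3R)-3-(4-hydroxyphenyl)-2-[(3S,4R)-5,6,7,8-tetrahydroxy-4-(4-hydroxyphenyl)-2-oxochroman-3-yl]-3-(2,4,6-trihydroxyphenyl)propanoic acid | O=C(O)[C@@H]([C@H](c1ccc(O)cc1)c1c(O)cc(O)cc1O)[C@H]1C(=O)Oc2c(O)c(O)c(O)c(O)c2[C@H]1c1ccc(O)cc1 | intermediate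
24 | (3S,3′S,4R,4′R)-5,5′,6′,7,7′,8′-hexahydroxy-4,4′-bis(4-hydroxyphenyl)-[3,3′-bichromane]-2,2′-dione | O=C1Oc2cc(O)cc(O)c2[C@@H](c2ccc(O)cc2)[C@H]1[C@H]1C(=O)Oc2c(O)c(O)c(O)c(O)c2[C@H]1c1ccc(O)cc1 | target

## Step count and least certain steps

Total step count: 9. Longest linear sequence: 9 steps (1 to 24); 5, 8, 10, 15 and 20 enter as purchased compounds.

**Step 8 (key step).**
- What may go wrong: ionisation of the C4–C3′ bond to a 4-methoxybenzyl cation before the arene arrives, which would scramble C4; cleavage of C4–C3 towards the more Lewis-basic methyl ester; Lewis-acid enolisation at C3′ after the protonation, with drift to the trans lactone.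
- Fallback (from 19, back at 22): 20 is lithiated with n-BuLi to (2,4,6-trimethoxyphenyl)lithium F1 and converted with CuBr·SMe2 into lithium bis(2,4,6-trimethoxyphenyl)cuprate F2. F2 is added to 19 in THF/Et2O at −78 to −20 °C, with BF3·OEt2 if needed. This homoconjugate addition is a purely bimolecular substitution at the benzylic cyclopropane carbon with inversion and no cation. The resulting lithium enolate of lactone B is quenched at −78 °C with acetic acid on the face anti to the C4′ aryl group, which gives 22.

**Step 7.**
- What may go wrong: poor facial selectivity of the hydrogen-atom transfer (delivery on the aryl side gives the trans ester), or ring opening of the cyclopropyl radical.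
- Fallback (from 18, back at 19): a two-electron route. Activated zinc is inserted into the C–Br bond (THF, 0 °C) to give the Reformatsky reagent F3, which is protonated at −78 °C with the bulky 2,6-di-tert-butyl-4-methylphenol from the open face to give 19.

**Step 6.**
- What may go wrong: attack of the hard lithium enolate on the aryl-lactone carbonyl instead of conjugate addition, slow closure onto the dibrominated carbon, or base-induced migration of the exocyclic double bond.
- Fallback (from 14, back at 19): methyl bromonitroacetate F4 (from methyl nitroacetate and N-bromosuccinimide) is used with K2CO3 in THF. The soft nitronate adds and closes to the nitrocyclopropane F5. Denitration with Bu3SnH and AIBN (toluene, 80 °C) passes through the same C3 radical as step 7 and gives 19.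

**Step 3.**
- What may go wrong: slow insertion of the aryl–rhodium species next to the peri 5-methoxy group, so that protodeboronation of 8 takes over, and erosion of the enantiomeric purity.
- Fallback (from 4, back at 9):
  1. Pechmann condensation of 4 with ethyl 3-(4-methoxyphenyl)-3-oxopropanoate (MeSO3H) gives 5,6,7,8-tetramethoxy-4-(4-methoxyphenyl)-2H-chromen-2-one F6.
  2. Aqueous NaOH opens it to the disodium (Z)-3-(2-oxido-3,4,5,6-tetramethoxyphenyl)-3-(4-methoxyphenyl)acrylate F7.
  3. Asymmetric hydrogenation with [Rh(nbd)2]BF4 and a chiral bisphosphine gives the disodium (R)-3,3-diarylpropanoate F8.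
  4. Acidification relactonises F8 to 9.

**Step 9.**
- What may go wrong: incomplete cleavage of some of the ten methyl groups, air oxidation of the tetrahydroxybenzene ring during isolation, and acid-promoted epimerisation at C3 or C3′ on long exposure.
- Fallback (from 22, back at 24): after BBr3 and aqueous work-up under argon the crude polyphenol is acetylated (Ac2O, catalytic Sc(OTf)3, MeCN) to the octaacetate F9. F9 is purified by chromatography and deacetylated with HCl in aqueous acetone under argon to give 24.

## Further compounds

F1 | step 8 | (2,4,6-trimethoxyphenyl)lithium | [Li]c1c(OC)cc(OC)cc1OC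
F2 | step 8 | lithium bis(2,4,6-trimethoxyphenyl)cuprate | [Li+].COc1cc(OC)c([Cu-]c2c(OC)cc(OC)cc2OC)c(OC)c1
F3 | step 7 | methyl (1R,3S,4′R)-2-(bromozincio)-5′,6′,7′,8′-tetramethoxy-3,4′-bis(4-methoxyphenyl)-2′-oxospiro[cyclopropane-1,3′-chromane]-2-carboxylate | O=C1Oc2c(OC)c(OC)c(OC)c(OC)c2[C@@H](c2ccc(OC)cc2)[C@]13C([Zn]Br)(C(=O)OC)[C@H]3c1ccc(OC)cc1
F4 | step 6 | methyl bromonitroacetate | COC(=O)C(Br)[N+](=O)[O-]
F5 | step 6 | methyl (1S,3S,4′R)-5′,6′,7′,8′-tetramethoxy-3,4′-bis(4-methoxyphenyl)-2-nitro-2′-oxospiro[cyclopropane-1,3′-chromane]-2-carboxylate | O=C1Oc2c(OC)c(OC)c(OC)c(OC)c2[C@@H](c2ccc(OC)cc2)[C@]13C([N+](=O)[O-])(C(=O)OC)[C@H]3c1ccc(OC)cc1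
F6 | step 3 | 5,6,7,8-tetramethoxy-4-(4-methoxyphenyl)-2H-chromen-2-one | O=C1C=C(c2ccc(OC)cc2)c2c(OC)c(OC)c(OC)c(OC)c2O1
F7 | step 3 | disodium (Z)-3-(2-oxido-3,4,5,6-tetramethoxyphenyl)-3-(4-methoxyphenyl)acrylate | [Na+].[Na+].[O-]C(=O)/C=C(/c1ccc(OC)cc1)c1c([O-])c(OC)c(OC)c(OC)c1OC
F8 | step 3 | disodium (R)-3-(2-oxido-3,4,5,6-tetramethoxyphenyl)-3-(4-methoxyphenyl)propanoate | [Na+].[Na+].[O-]C(=O)C[C@H](c1ccc(OC)cc1)c1c([O-])c(OC)c(OC)c(OC)c1OC
F9 | step 9 | octaacetate of 24 | O=C1Oc2cc(OC(C)=O)cc(OC(C)=O)c2[C@@H](c2ccc(OC(C)=O)cc2)[C@H]1[C@H]1C(=O)Oc2c(OC(C)=O)c(OC(C)=O)c(OC(C)=O)c(OC(C)=O)c2[C@H]1c1ccc(OC(C)=O)cc1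
A1 | alternative 1 | (2S,3S)-2-(pentamethoxybenzyl)-3-(2,4,6-trimethoxybenzyl)-N1,N4-di(quinolin-8-yl)succinamide | COc1cc(OC)cc(OC)c1C[C@H](C(=O)Nc1cccc2cccnc12)[C@H](Cc1c(OC)c(OC)c(OC)c(OC)c1OC)C(=O)Nc1cccc2cccnc12
A2 | alternative 1 | 4-iodoanisole | COc1ccc(I)cc1
A3 | alternative 1 | (2S,3S)-bis(diarylmethyl)succinic bis(quinolin-8-yl)amide, R at both diarylmethine carbons | COc1cc(OC)cc(OC)c1[C@@H](c1ccc(OC)cc1)[C@H](C(=O)Nc1cccc2cccnc12)[C@H]([C@@H](c1c(OC)c(OC)c(OC)c(OC)c1OC)c1ccc(OC)cc1)C(=O)Nc1cccc2cccnc12
A4 | alternative 2 | 3,5-dimethoxyphenyl 2,3,4,5-tetramethoxyphenyl (E,E)-2,3-bis(4-hydroxybenzylidene)succinate | O=C(Oc1cc(OC)cc(OC)c1)/C(=C/c1ccc(O)cc1)/C(=C\c1ccc(O)cc1)C(=O)Oc1cc(OC)c(OC)c(OC)c1OC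
A5 | alternative 2 | hexamethyl ether of 24 (benzo-ring methoxy groups, free 4-hydroxyphenyl groups) | O=C1Oc2cc(OC)cc(OC)c2[C@@H](c2ccc(O)cc2)[C@H]1[C@H]1C(=O)Oc2c(OC)c(OC)c(OC)c(OC)c2[C@H]1c1ccc(O)cc1
A6 | alternative 3 | 5,5′,6′,7,7′,8′-hexamethoxy-4,4′-bis(4-methoxyphenyl)-2H,2′H-[3,3′-bichromene]-2,2′-dione | O=C1Oc2cc(OC)cc(OC)c2C(c2ccc(OC)cc2)=C1C1=C(c2ccc(OC)cc2)c2c(OC)c(OC)c(OC)c(OC)c2OC1=O
A7 | alternative 3 | octamethyl ether of 24 | O=C1Oc2cc(OC)cc(OC)c2[C@@H](c2ccc(OC)cc2)[C@H]1[C@H]1C(=O)Oc2c(OC)c(OC)c(OC)c(OC)c2[C@H]1c1ccc(OC)cc1
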